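Amounts first: in the runs so far, the highest triple product goes with how much reagent stands against each substrate.

| setting | summer | spring | dusk | flask |
|---|---|---|---|---|
| substrate | 0.14 M | 0.22 M | 0.10 M | 0.10 M |
| reagent | 0.15 M | 0.15 M | 0.075 M | 0.150 M |
| remark | run made earlier | run made earlier | run made earlier |  |
| time |  |  |  | 8.0 min |

| run | time / min | triple product / % |
|---|---|---|
| summer | 1.00 | 1.4 |
| summer | 2.00 | 6.0 |
| summer | 5.00 | 5.5 |
| summer | 10.0 | 2.0 |
| spring | 1.00 | 1.2 |
| spring | 2.00 | 3.0 |
| spring | 5.00 | 2.4 |
| spring | 10.0 | 0.7 |
| dusk | 1.00 | 0 |
| dusk | 2.00 | 1.2 |
| dusk | 5.00 | 3.0 |
| dusk | 10.0 | 0.6 |

(readings scatter by 0.5 percentage points)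

1. when, up to 8.0 min, the flask holds most triple product
2. the amount of triple product, in percent of the substrate charged, at that time
3. the first time at which triple product reaches 5.3%, in the same percent, in min

- percentages count the substrate that a species holds: one side product counts as two
- the numbers in the tables scatter with a standard deviation of 0.5 percentage points
- steps thought possible: substrate + reagent -> first product + by-product; reagent + first product -> double product + by-product; reagent + double product -> triple product + by-product; triple product -> over-reaction product; substrate + double product -> side product

The highest readings are 6.0% in summer at 1.07 equivalents, 3.0% in spring at 0.682 and 3.0% at dusk at 0.750. Divide the rate of double product to triple product by its rate to side product: double product and time drop out, and reagent over substrate stays, as in a selectivity factor. So you try one power of the equivalents, but the quotients run 5.60%, 4.40%, 4.00%, a drift. Divide by the square instead and you get 5.23%, 6.45%, 5.33%, and the scatter on the spring quotient is 1.1 percentage points. The square is read from the runs, not derived. The mean of these quotients is the peak coefficient, 5.67%, the highest reading per squared equivalent.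

The flask has 1.50 equivalents, beyond every run, and my reckoning gives 12.8%. Can the reagent pay for that? Each triple product takes 3 reagent, so the flask's charge allows 50.0% if no other path takes any, well above it, and that objection falls. The readings also stand minutes apart, so a peak can hide between them; I leave that uncorrected.

The forecast is lower than my reckoning: 9.5% (7.5% to 13%) at 4.2 min (3 min to 5.5 min), with 5.3% reached at 1.9 min (1.4 min to 2.5 min), on the ground that “The height of the peak depends on reagent per substrate”.

The flask peaks at 10.6% at 4.01 min and reaches 5.3% at 1.57 min, sooner than forecast; the coefficient's figure stands higher.

    substrate + reagent → first product + by-product (k = 2.14 M⁻¹ min⁻¹)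
    reagent + first product → double product + by-product (k = 11.7 M⁻¹ min⁻¹)
    reagent + double product → triple product + by-product (k = 5.81 M⁻¹ min⁻¹)
    triple product → over-reaction product (k = 0.332 min⁻¹)
    substrate + double product → side product (k = 2.58 M⁻¹ min⁻¹)

In the flask, double product goes to triple product 3.38 times as fast as to side product at the charge. At 4.01 min, with 27.1% of the reagent and 43.2% of the substrate left, it is still twice as fast. In the neighbour flask with 0.037 M of reagent, 0.370 equiv, the coefficient gives 0.776%; computed, that flask reaches 0.621%.

The numbers in the tables are calculated from invented constants, and the scatter is random.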